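The oxolane is numbered O1, C2 (guaiacyl ring A), C3 (CH2OH), C4 (carbinol Cα with catechol ring B), C5. The plan exploits two facts: C5 is a bare CH2 flanked by O1 and C4, and the C4–Cα bond can be read as the old double bond of a ring B styrene. The oxolane is therefore opened at O1–C5 and C5–C4, with Cα–O as the third bond. A single Prins reaction with formaldehyde closes the ring, makes all three bonds and sets C4 and Cα. Its precursor is the (1S,2R)-(E)-homoallylic alcohol from an Evans syn-aldol: ring A as a deactivating pivalate, ring B as donating silyl ethers, the C3 arm as a pivalate that hands its oxygen to Cα.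

Key step: step 8

Remark: the descriptors are read from the target SMILES, (2S,3R,4S) for the all-trans oxolane and (R) for Cα; the aldol-syn precursor is (1S,2R), with 1-OH and 2-CH2O anti along the butenol chain.

Step 1
Reactants: 1 3,4-dihydroxybenzaldehyde
Product: 2 3,4-bis[(tert-butyldimethylsilyl)oxy]benzaldehyde
Conditions: TBSCl (2.5 equiv), imidazole (5 equiv), DMF, 0 °C to rt
Reagents that add atoms: tert-butyldimethylsilyl chloride, CC(C)(C)[Si](C)(C)Cl
Why: Imidazole-promoted silyl ether formation on both phenols leaves the aldehyde untouched and makes ring B a donor for the later cation at Cα; no stereocentre is involved.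

Step 2
Reactants: 2 3,4-bis[(tert-butyldimethylsilyl)oxy]benzaldehyde; 3 (2-carboxyethyl)triphenylphosphonium bromide
Product: 5 (3E)-4-{3,4-bis[(tert-butyldimethylsilyl)oxy]phenyl}but-3-enoic acid, via carboxylate ylide 4 (not isolated)
Conditions: 3 (1.3 equiv), NaN(SiMe3)2 (2.6 equiv), THF, 0 °C; then 2, −78 °C to rt; 1 M HCl to pH 3, 0 °C
Reagents that add atoms: none
Why: Wittig olefination of the aryl aldehyde with the carboxylate-bearing ylide 4, a pairing expected to favour the (E)-styrylacetic acid, under a non-nucleophilic amide base that should spare the aryl silyl ethers; no stereocentre is formed and residual (Z)-acid can be removed by crystallisation.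

Step 3
Reactants: 5 (3E)-4-{3,4-bis[(tert-butyldimethylsilyl)oxy]phenyl}but-3-enoic acid; 6 (4S)-4-benzyl-1,3-oxazolidin-2-one
Product: 8 (4S)-4-benzyl-3-[(3E)-4-{3,4-bis[(tert-butyldimethylsilyl)oxy]phenyl}but-3-enoyl]-1,3-oxazolidin-2-one, via pivalic mixed anhydride 7 (not isolated)
Conditions: PivCl (1.1 equiv), Et3N (2.5 equiv), THF, −20 °C; then 6, LiCl (1.1 equiv), −20 °C to rt
Reagents that add atoms: none
Why: Acylation of the oxazolidinone nitrogen by the mixed anhydride 7 (acyl transfer under LiCl/Et3N activation) is mild enough to leave the β,γ-alkene in conjugation with ring B, and the auxiliary centre is untouched.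

Step 4
Reactants: 9 vanillin
Product: 10 4-formyl-2-methoxyphenyl pivalate
Conditions: PivCl (1.2 equiv), Et3N (1.5 equiv), 4-(dimethylamino)pyridine (5 mol %), CH2Cl2, 0 °C to rt
Reagents that add atoms: pivaloyl chloride, CC(C)(C)C(Cl)=O
Why: Esterification of the phenol gives a hindered, electron-withdrawing ester that later keeps ring A from stabilising a cation at C2; no stereocentre is involved.

Step 5
Reactants: 8 (4S)-4-benzyl-3-[(3E)-4-{3,4-bis[(tert-butyldimethylsilyl)oxy]phenyl}but-3-enoyl]-1,3-oxazolidin-2-one; 10 4-formyl-2-methoxyphenyl pivalate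
Product: 13 (4S)-4-benzyl-3-[(2S,3S)-2-[(E)-2-{3,4-bis[(tert-butyldimethylsilyl)oxy]phenyl}ethenyl]-3-hydroxy-3-[3-methoxy-4-(pivaloyloxy)phenyl]propanoyl]-1,3-oxazolidin-2-one, via boron dienolate 11 (not isolated), via boron aldolate 12 (not isolated)
Conditions: Bu2BOTf (1.2 equiv), i-Pr2NEt (1.4 equiv), CH2Cl2, −78 to 0 °C; then 10 (1.2 equiv), −78 to 0 °C; pH 7 phosphate buffer, MeOH, aq. H2O2, 0 °C
Reagents that add atoms: none
Why: Evans syn-aldol addition, in which soft enolisation gives the (Z)-dibutylboron dienolate 11 that should react at its α-carbon with 10 through a chair-like Zimmerman–Traxler transition state on the face away from the benzyl group, setting both new centres (2S,3S), the future C3 and C2 of the oxolane.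

Step 6
Reactants: 13 the syn-aldol adduct
Product: 14 4-[(1S,2R,3E)-4-{3,4-bis[(tert-butyldimethylsilyl)oxy]phenyl}-1-hydroxy-2-(hydroxymethyl)but-3-en-1-yl]-2-methoxyphenyl pivalate
Conditions: LiBH4 (1.5 equiv), H2O (1.5 equiv), Et2O/THF, 0 °C
Reagents that add atoms: none
Why: Reductive cleavage of the N-acyl oxazolidinone by borohydride attack at the exocyclic carbonyl should outpace reduction of the hindered aryl pivalate in a short, cold reaction (any phenol set free would be re-esterified by the acid chloride of step 7), and neither stereocentre is touched.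

Step 7
Reactants: 14 the 1,3-diol
Product: 15 4-[(1S,2R,3E)-4-{3,4-bis[(tert-butyldimethylsilyl)oxy]phenyl}-1-hydroxy-2-[(pivaloyloxy)methyl]but-3-en-1-yl]-2-methoxyphenyl pivalate
Conditions: PivCl (1.2 equiv), pyridine (3 equiv), CH2Cl2, −20 to 0 °C
Reagents that add atoms: pivaloyl chloride, CC(C)(C)C(Cl)=O
Why: Chemoselective esterification of the primary hydroxyl with the bulky acid chloride, the hindered secondary benzylic hydroxyl at the future C2 being left free for hemiformal formation; the ester is placed on the C3 arm as the neighbouring group for Cα.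

Step 8
Reactants: 15 the (1S,2R)-(E)-homoallylic alcohol; 16 formaldehyde (charged as paraformaldehyde)
Product: 21 [(2S,3R,4S)-4-[(R)-{3,4-bis[(tert-butyldimethylsilyl)oxy]phenyl}(hydroxy)methyl]-2-[3-methoxy-4-(pivaloyloxy)phenyl]oxolan-3-yl]methyl pivalate, via hemiformal 17 (not isolated), via oxocarbenium ion 18 (not isolated), via benzylic cation 19 (not isolated), via dioxepanylium ion 20 (not isolated)
Conditions: (CH2O)n (3 equiv), In(OTf)3 (20 mol %), 2,6-di-tert-butylpyridine (30 mol %), CH2Cl2, 0 °C to rt; aq. NaHCO3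
Reagents that add atoms: none
Why: In(OTf)3 turns hemiformal 17 into the O1=C5 oxocarbenium ion 18, whose carbon C5 is attacked by the inner styrene carbon C4 in the Markovnikov sense, so that the charge lands on Cα beside the silyloxy-substituted ring B, while the pivalate on ring A keeps C2 from ionising and slows the 2-oxonia-Cope shift. The nearest reaction type is the Lewis-acid oxonium-Prins ring closure of 4-aryl homoallylic alcohols with aldehydes, which ends in a benzylic cation outside the new oxolane and has been terminated by internal as well as external nucleophiles. The oxolane closes in the 5-exo-trig mode with respect to the styrene (the C5=O1 bond lies inside the forming ring), and the seven-membered ring of 20 is only transient. C4 is controlled by the C2 and C3 centres through an envelope transition state that holds ring A, the CH2OPiv arm and the styryl terminus pseudo-equatorial, which gives the 2,3-trans-3,4-trans ring. Cα is controlled by the (E)-alkene, which delivers cation 19 with H4 syn to ring B (least allylic strain), and by the carbonyl oxygen of the C3 arm, which should reach only the C3 side of that cation, anti to the new C4–C5 bond, to give 20; the water set free on ionisation then opens 20 at the acyl carbon with retention at Cα, and collapse to the primary ester gives 21 (a Cα ester, if formed, converges in step 9). The step thus needs Markovnikov regioselectivity, 3,4-trans selectivity and C3-side capture of the cation: ring B secures the first, the aldol-derived centres the second and the neighbouring pivalate the third, since an external nucleophile would be expected to prefer the open C5 side and give the Cα epimer.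

Step 9
Reactants: 21 the oxolane bis-pivalate
Product: 22 4-[(2S,3R,4S)-4-[(R)-{3,4-bis[(tert-butyldimethylsilyl)oxy]phenyl}(hydroxy)methyl]-3-(hydroxymethyl)oxolan-2-yl]-2-methoxyphenol
Conditions: i-Bu2AlH (7 equiv), CH2Cl2, −78 °C; MeOH, then aq. potassium sodium tartrate
Reagents that add atoms: none
Why: Hydride cleavage of both pivalates (ester reduction) at low temperature avoids basic solvolysis, so the silyl ethers stay on ring B and no phenoxide para to Cα is formed that could expel the Cα oxygen; no stereocentre is touched.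

Step 10
Reactants: 22 the ring B bis-silyl ether
Product: 23 4-[(R)-hydroxy[(3S,4R,5S)-4-(hydroxymethyl)-5-(4-hydroxy-3-methoxyphenyl)oxolan-3-yl]methyl]benzene-1,2-diol (CNP0197133.1)
Conditions: Bu4NF (2.5 equiv), AcOH (2.5 equiv), THF, 0 °C, argon
Reagents that add atoms: none
Why: Fluoride-induced desilylation of the two aryl silyl ethers, buffered with acetic acid so that catechol autoxidation and quinone-methide formation at Cα or C2 are not triggered, should release the target with all four stereocentres intact.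

Compound list
1 | 3,4-dihydroxybenzaldehyde | O=Cc1ccc(O)c(O)c1 | starting material
2 | 3,4-bis[(tert-butyldimethylsilyl)oxy]benzaldehyde | O=Cc1ccc(O[Si](C)(C)C(C)(C)C)c(O[Si](C)(C)C(C)(C)C)c1 | intermediate
3 | (2-carboxyethyl)triphenylphosphonium bromide | [Br-].OC(=O)CC[P+](c1ccccc1)(c1ccccc1)c1ccccc1 | starting material
4 | sodium 3-(triphenyl-λ5-phosphanylidene)propanoate (carboxylate ylide, not isolated) | [Na+].[O-]C(=O)CC=P(c1ccccc1)(c1ccccc1)c1ccccc1 | intermediate
5 | (3E)-4-{3,4-bis[(tert-butyldimethylsilyl)oxy]phenyl}but-3-enoic acid | OC(=O)C/C=C/c1ccc(O[Si](C)(C)C(C)(C)C)c(O[Si](C)(C)C(C)(C)C)c1 | intermediate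
6 | (4S)-4-benzyl-1,3-oxazolidin-2-one | O=C1N[C@@H](Cc2ccccc2)CO1 | starting material
7 | mixed anhydride of 5 with pivalic acid (not isolated) | CC(C)(C)C(=O)OC(=O)C/C=C/c1ccc(O[Si](C)(C)C(C)(C)C)c(O[Si](C)(C)C(C)(C)C)c1 | intermediate
8 | (4S)-4-benzyl-3-[(3E)-4-{3,4-bis[(tert-butyldimethylsilyl)oxy]phenyl}but-3-enoyl]-1,3-oxazolidin-2-one | O=C(C/C=C/c1ccc(O[Si](C)(C)C(C)(C)C)c(O[Si](C)(C)C(C)(C)C)c1)N1[C@@H](Cc2ccccc2)COC1=O | intermediate
9 | vanillin | COc1cc(C=O)ccc1O | starting material
10 | 4-formyl-2-methoxyphenyl pivalate | COc1cc(C=O)ccc1OC(=O)C(C)(C)C | intermediate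
11 | (1Z,3E)-O-dibutylboryl dienolate of 8 (not isolated) | CCCCB(CCCC)O/C(=C\C=C\c1ccc(O[Si](C)(C)C(C)(C)C)c(O[Si](C)(C)C(C)(C)C)c1)N1[C@@H](Cc2ccccc2)COC1=O | intermediate
12 | O-dibutylboryl aldolate of 13 (not isolated) | COc1cc(ccc1OC(=O)C(C)(C)C)[C@@H](OB(CCCC)CCCC)[C@@H](C(=O)N1[C@@H](Cc2ccccc2)COC1=O)/C=C/c1ccc(O[Si](C)(C)C(C)(C)C)c(O[Si](C)(C)C(C)(C)C)c1 | intermediate
13 | (4S)-4-benzyl-3-[(2S,3S)-2-[(E)-2-{3,4-bis[(tert-butyldimethylsilyl)oxy]phenyl}ethenyl]-3-hydroxy-3-[3-methoxy-4-(pivaloyloxy)phenyl]propanoyl]-1,3-oxazolidin-2-one | COc1cc(ccc1OC(=O)C(C)(C)C)[C@@H](O)[C@@H](C(=O)N1[C@@H](Cc2ccccc2)COC1=O)/C=C/c1ccc(O[Si](C)(C)C(C)(C)C)c(O[Si](C)(C)C(C)(C)C)c1 | intermediate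
14 | 4-[(1S,2R,3E)-4-{3,4-bis[(tert-butyldimethylsilyl)oxy]phenyl}-1-hydroxy-2-(hydroxymethyl)but-3-en-1-yl]-2-methoxyphenyl pivalate | COc1cc(ccc1OC(=O)C(C)(C)C)[C@@H](O)[C@@H](CO)/C=C/c1ccc(O[Si](C)(C)C(C)(C)C)c(O[Si](C)(C)C(C)(C)C)c1 | intermediate
15 | 4-[(1S,2R,3E)-4-{3,4-bis[(tert-butyldimethylsilyl)oxy]phenyl}-1-hydroxy-2-[(pivaloyloxy)methyl]but-3-en-1-yl]-2-methoxyphenyl pivalate | COc1cc(ccc1OC(=O)C(C)(C)C)[C@@H](O)[C@@H](COC(=O)C(C)(C)C)/C=C/c1ccc(O[Si](C)(C)C(C)(C)C)c(O[Si](C)(C)C(C)(C)C)c1 | intermediate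
16 | formaldehyde (used as paraformaldehyde) | C=O | starting material
17 | O-(hydroxymethyl) hemiformal of 15 (not isolated) | COc1cc(ccc1OC(=O)C(C)(C)C)[C@@H](OCO)[C@@H](COC(=O)C(C)(C)C)/C=C/c1ccc(O[Si](C)(C)C(C)(C)C)c(O[Si](C)(C)C(C)(C)C)c1 | intermediate
18 | O1-methylene oxocarbenium ion (triflate counter-ion, not isolated) | COc1cc(ccc1OC(=O)C(C)(C)C)[C@@H]([O+]=C)[C@@H](COC(=O)C(C)(C)C)/C=C/c1ccc(O[Si](C)(C)C(C)(C)C)c(O[Si](C)(C)C(C)(C)C)c1 | intermediate
19 | (2S,3R,4S)-oxolane with the cationic centre at Cα (not isolated) | COc1cc(ccc1OC(=O)C(C)(C)C)[C@H]2OC[C@@H]([CH+]c3ccc(O[Si](C)(C)C(C)(C)C)c(O[Si](C)(C)C(C)(C)C)c3)[C@@H]2COC(=O)C(C)(C)C | intermediate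
20 | trans-fused 2-tert-butyl-1,3-dioxepan-2-ylium ion bridging Cα–O and the C3 CH2–O (not isolated) | COc1cc(ccc1OC(=O)C(C)(C)C)[C@H]2OC[C@@H]([C@@H](O3)c4ccc(O[Si](C)(C)C(C)(C)C)c(O[Si](C)(C)C(C)(C)C)c4)[C@@H]2CO[C+]3C(C)(C)C | intermediate
21 | [(2S,3R,4S)-4-[(R)-{3,4-bis[(tert-butyldimethylsilyl)oxy]phenyl}(hydroxy)methyl]-2-[3-methoxy-4-(pivaloyloxy)phenyl]oxolan-3-yl]methyl pivalate | COc1cc(ccc1OC(=O)C(C)(C)C)[C@H]2OC[C@@H]([C@@H](O)c3ccc(O[Si](C)(C)C(C)(C)C)c(O[Si](C)(C)C(C)(C)C)c3)[C@@H]2COC(=O)C(C)(C)C | intermediate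
22 | 4-[(2S,3R,4S)-4-[(R)-{3,4-bis[(tert-butyldimethylsilyl)oxy]phenyl}(hydroxy)methyl]-3-(hydroxymethyl)oxolan-2-yl]-2-methoxyphenol | COc1cc(ccc1O)[C@H]2OC[C@@H]([C@@H](O)c3ccc(O[Si](C)(C)C(C)(C)C)c(O[Si](C)(C)C(C)(C)C)c3)[C@@H]2CO | intermediate
23 | 4-[(R)-hydroxy[(3S,4R,5S)-4-(hydroxymethyl)-5-(4-hydroxy-3-methoxyphenyl)oxolan-3-yl]methyl]benzene-1,2-diol (CNP0197133.1) | COc1cc([C@H]2OC[C@@H]([C@@H](O)c3ccc(O)c(O)c3)[C@@H]2CO)ccc1O | target

Total step count: 10.
Longest linear sequence: 9 steps (steps 1, 2, 3, 5, 6, 7, 8, 9 and 10 from 3,4-dihydroxybenzaldehyde); step 4 is a one-step branch from vanillin.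

Steps most likely to fail

Step 8. The Cα cation may be captured by an external oxygen nucleophile on the open C5 side before the arm pivalate closes, or the carbinol may re-ionise, so that Cα forms with poor or inverted selectivity. Further drains are protonation of the styrene followed by closure of the C2 hydroxyl onto Cα, and Friedel–Crafts closure of ring A onto Cα. The fallback sets Cα by carbonyl reduction instead of cation capture. Setting out from 15, the same formaldehyde ring closure is run with a few equivalents of added water and without any demand on Cα, which should give the Cα-epimeric carbinol mixture F1. MnO2 in CH2Cl2 should oxidise both epimers to the aryl ketone F2. Corey–Bakshi–Shibata reduction of F2 (BH3·SMe2, (3aS)-1-methyl-3,3-diphenyltetrahydro-1H,3H-pyrrolo[1,2-c][1,3,2]oxazaborole, THF, −20 °C) should then give the (R)-carbinol, because catalyst control and the Felkin–Anh preference for hydride attack anti to the more substituted C3 point the same way. The fallback comes back to the route at 21.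

Step 5. The extended dienolate may react through its γ-carbon, or the boron aldolate may revert and lose facial selectivity. The fallback changes the auxiliary and the enolate metal. Setting out from acid 5, coupling with (4S)-4-benzyl-1,3-thiazolidine-2-thione (N,N'-dicyclohexylcarbodiimide, 4-(dimethylamino)pyridine, CH2Cl2) should give the N-acyl thiazolidinethione F3. Its chlorotitanium enolate (TiCl4, i-Pr2NEt, N-methylpyrrolidin-2-one, CH2Cl2, −78 °C) should add to 10 in the same syn sense to give the thiazolidinethione aldol adduct F4. NaBH4 in THF/EtOH at 0 °C should cleave this more labile acyl group, and the fallback comes back to the route at diol 14.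

Step 2. The olefination may be incompletely (E)-selective, or the basic ylide solution may cleave aryl silyl ethers; either would feed the wrong material into the stereocontrol of step 8. The fallback builds the alkene by metathesis. Setting out from aldehyde 2, methylenation with Ph3P=CH2 (from methyltriphenylphosphonium bromide and NaN(SiMe3)2, THF) should give 3,4-bis[(tert-butyldimethylsilyl)oxy]styrene F5. Cross-metathesis of F5 with but-3-enoic acid (second-generation Grubbs catalyst, CH2Cl2, 40 °C) should give the thermodynamically favoured (E)-acid, and the fallback comes back to the route at 5.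

Further compounds
F1 | step 8 | [(2S,3R,4S)-4-[{3,4-bis[(tert-butyldimethylsilyl)oxy]phenyl}(hydroxy)methyl]-2-[3-methoxy-4-(pivaloyloxy)phenyl]oxolan-3-yl]methyl pivalate, mixture of Cα epimers | COc1cc(ccc1OC(=O)C(C)(C)C)[C@H]2OC[C@@H](C(O)c3ccc(O[Si](C)(C)C(C)(C)C)c(O[Si](C)(C)C(C)(C)C)c3)[C@@H]2COC(=O)C(C)(C)C
F2 | step 8 | [(2S,3R,4S)-4-{3,4-bis[(tert-butyldimethylsilyl)oxy]benzoyl}-2-[3-methoxy-4-(pivaloyloxy)phenyl]oxolan-3-yl]methyl pivalate | COc1cc(ccc1OC(=O)C(C)(C)C)[C@H]2OC[C@@H](C(=O)c3ccc(O[Si](C)(C)C(C)(C)C)c(O[Si](C)(C)C(C)(C)C)c3)[C@@H]2COC(=O)C(C)(C)C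
F3 | step 5 | (3E)-1-[(4S)-4-benzyl-2-thioxo-1,3-thiazolidin-3-yl]-4-{3,4-bis[(tert-butyldimethylsilyl)oxy]phenyl}but-3-en-1-one | O=C(C/C=C/c1ccc(O[Si](C)(C)C(C)(C)C)c(O[Si](C)(C)C(C)(C)C)c1)N1[C@@H](Cc2ccccc2)CSC1=S
F4 | step 5 | 4-[(1S,2S,3E)-2-{[(4S)-4-benzyl-2-thioxo-1,3-thiazolidin-3-yl]carbonyl}-4-{3,4-bis[(tert-butyldimethylsilyl)oxy]phenyl}-1-hydroxybut-3-en-1-yl]-2-methoxyphenyl pivalate | COc1cc(ccc1OC(=O)C(C)(C)C)[C@@H](O)[C@@H](C(=O)N1[C@@H](Cc2ccccc2)CSC1=S)/C=C/c1ccc(O[Si](C)(C)C(C)(C)C)c(O[Si](C)(C)C(C)(C)C)c1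
F5 | step 2 | 3,4-bis[(tert-butyldimethylsilyl)oxy]styrene | C=Cc1ccc(O[Si](C)(C)C(C)(C)C)c(O[Si](C)(C)C(C)(C)C)c1
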